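**Retrosynthetic overview**

1. The target is a 7-oxabicyclo[4.1.0]hept-3-en-2-one: C1 is the farnesyl-bearing oxirane carbon, C2 the ketone, C3=C4 the alkene with the 4-methyl group, C5 the acetoxy carbon, C6 the oxirane CH, O7 the oxirane oxygen. The route rests on C5 being an allylic carbinol held between alkene carbon C4 and oxirane carbon C6.
2. Endgame: C5 acetylation, C2 desilylation and C2 oxidation of an all-cis C5 alcohol / C2 silyl ether.
3. Key disconnection C4–C5: intramolecular Nozaki–Hiyama–Kishi addition of a (Z)-C4 alkenyl iodide to a C5 epoxy aldehyde. Ring order: oxirane first (acyclic, reagent-controlled Sharpless epoxidation), then the six-membered ring.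
4. The epoxy aldehyde comes from a (Z,Z)-dienyl primary allylic alcohol. Both trisubstituted alkenes come from hydroxyl-directed Red-Al/iodine on propargylic alcohols, the C1–C2 bond from an alkenyllithium and an ynal, and the temporary C2 stereocentre from asymmetric transfer hydrogenation.
5. Starting materials: (2E,6E)-farnesyl bromide (1), propargyl alcohol (2) and 2-butynal (3).

Key step: step 12

Remark: the locants C1–C6 and O7 of the final bicycle are used for every intermediate; "farnesyl" means (2E,6E)-3,7,11-trimethyldodeca-2,6,10-trien-1-yl.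
Assumption: in the transfer hydrogenation of the ynone the alkynyl group is taken as the π-substituent recognised by the Ru–TsDPEN catalyst, as with alkyl alkynyl ketones. C2 is a temporary centre (oxidised in the last step), so the enantiomeric purity of the target rests on the epoxidation.

**Route**

Step 1
Reactants: 1 (2E,6E)-farnesyl bromide; 2 propargyl alcohol
Product: 4 (5E,9E)-6,10,14-trimethylpentadeca-5,9,13-trien-2-yn-1-ol
Conditions: CuI (10 mol%), K2CO3, n-Bu4NI (10 mol%), DMF, rt
Reagents that add atoms: none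
Why: Under carbonate base the terminal alkyne forms a copper(I) acetylide that displaces the primary allylic bromide at its α-carbon (copper-catalysed alkyne–allyl halide coupling), so the 2E,6E triene is kept and the hydroxyl group needs no protection.

Step 2
Reactants: 4 (5E,9E)-6,10,14-trimethylpentadeca-5,9,13-trien-2-yn-1-ol
Product: 6 (2Z,5E,9E)-3-iodo-6,10,14-trimethylpentadeca-2,5,9,13-tetraen-1-ol, via cyclic sodium alkenyl(alkoxy)bis(2-methoxyethoxy)aluminate 5 (not isolated)
Conditions: Red-Al (1.5 equiv), THF, 0 °C to rt; then I2 (excess), THF, −78 °C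
Reagents that add atoms: iodine, II
Why: The aluminium alkoxide delivers hydride to the alkyne carbon next to the carbinol and aluminium to the distal carbon in a trans sense (hydroxyl-directed trans-hydroalumination), and iodinolysis of the C–Al bond of 5 with retention should give only the 2Z iodoalkene with iodine on the future C1.

Step 3
Reactants: 6 (2Z,5E,9E)-3-iodo-6,10,14-trimethylpentadeca-2,5,9,13-tetraen-1-ol
Product: 7 4-methoxybenzyl ether of 6
Conditions: NaH, 4-methoxybenzyl chloride, n-Bu4NI (cat.), THF–DMF, 0 °C to rt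
Reagents that add atoms: 4-methoxybenzyl chloride, COc1ccc(CCl)cc1
Why: Williamson etherification; the 4-methoxybenzyl ether survives tert-butyllithium, Red-Al and silylation, cannot undergo the O-to-C silyl shift open to a γ-silyloxy alkenyllithium, and is later removed oxidatively without acid.

Step 4
Reactants: 7 4-methoxybenzyl ether of 6; 3 2-butynal
Product: 9 rac-(2Z)-3-farnesyl-1-(4-methoxybenzyloxy)hept-2-en-5-yn-4-ol, via (Z)-alkenyllithium 8 (not isolated)
Conditions: t-BuLi (2.1 equiv), Et2O, −78 °C; then 3, −78 °C; aq NH4Cl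
Reagents that add atoms: none
Why: Iodine–lithium exchange is fast at −78 °C and retains alkene geometry, and 1,2-addition of alkenyllithium 8 to the ynal forms the C1–C2 bond with C2 cis to C5; the new carbinol is racemic and is corrected in steps 5 and 6.

Step 5
Reactants: 9 rac-(2Z)-3-farnesyl-1-(4-methoxybenzyloxy)hept-2-en-5-yn-4-ol
Product: 10 (2Z)-3-farnesyl-1-(4-methoxybenzyloxy)hept-2-en-5-yn-4-one
Conditions: Dess–Martin periodinane, pyridine, CH2Cl2, 0 °C to rt
Reagents that add atoms: none
Why: Dess–Martin oxidation of a secondary alcohol that is both allylic and propargylic is fast under buffered, non-acidic conditions and leaves the ether and the polyene alone.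

Step 6
Reactants: 10 (2Z)-3-farnesyl-1-(4-methoxybenzyloxy)hept-2-en-5-yn-4-one
Product: 11 (2Z,4R)-3-farnesyl-1-(4-methoxybenzyloxy)hept-2-en-5-yn-4-ol
Conditions: Ru[(R,R)-TsDPEN](p-cymene) (2 mol%), i-PrOH, rt
Reagents that add atoms: none
Why: Noyori asymmetric transfer hydrogenation of an alkynyl ketone reduces only the C=O group, and with the alkyne as the π-substituent recognised by the catalyst the (R,R)-complex should deliver hydride to the face that gives the R propargylic alcohol.

Step 7
Reactants: 11 (2Z,4R)-3-farnesyl-1-(4-methoxybenzyloxy)hept-2-en-5-yn-4-ol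
Product: 13 (2Z,4S,5Z)-3-farnesyl-6-iodo-1-(4-methoxybenzyloxy)hepta-2,5-dien-4-ol, via cyclic sodium alanate 12 (not isolated)
Conditions: Red-Al (1.5 equiv), THF, 0 °C; then I2 (excess), THF, −78 °C
Reagents that add atoms: iodine, II
Why: A second hydroxyl-directed trans-hydroalumination–iodination places hydrogen on C3 and, through alanate 12, iodine on C4 cis to C2 (Z iodoalkene) without touching the C2 centre, whose descriptor changes from R to S only because the alkyne becomes an alkene.

Step 8
Reactants: 13 (2Z,4S,5Z)-3-farnesyl-6-iodo-1-(4-methoxybenzyloxy)hepta-2,5-dien-4-ol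
Product: 14 tert-butyldimethylsilyl ether of 13 at the C2 oxygen
Conditions: TBSOTf, 2,6-lutidine, CH2Cl2, −78 °C
Reagents that add atoms: tert-butyldimethylsilyl trifluoromethanesulfonate, CC(C)(C)[Si](C)(C)OS(=O)(=O)C(F)(F)F
Why: A silyl triflate with a hindered pyridine base silylates the hindered doubly allylic alcohol at low temperature without ionising it, and the silyl ether keeps C2 at the alcohol level so that the two ring oxygen functions stay distinct.

Step 9
Reactants: 14 tert-butyldimethylsilyl ether of 13
Product: 15 (2Z,4S,5Z)-4-(tert-butyldimethylsilyloxy)-3-farnesyl-6-iodohepta-2,5-dien-1-ol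
Conditions: DDQ, CH2Cl2–pH 7 buffer, 0 °C
Reagents that add atoms: none
Why: DDQ oxidises the electron-rich 4-methoxybenzyl ether through its benzylic cation and water releases the primary alcohol (oxidative PMB cleavage) under buffered neutral conditions that the silyl ether, the alkenyl iodide and the bis-allylic C2–H should tolerate at 0 °C.

Step 10
Reactants: 15 (2Z,4S,5Z)-4-(tert-butyldimethylsilyloxy)-3-farnesyl-6-iodohepta-2,5-dien-1-ol
Product: 16 [(2R,3R)-3-[(1S,2Z)-1-(tert-butyldimethylsilyloxy)-3-iodobut-2-en-1-yl]-3-farnesyloxiran-2-yl]methanol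
Conditions: Ti(OiPr)4 (1 equiv), D-(−)-diethyl tartrate (1.2 equiv), t-BuOOH, 4 Å MS, CH2Cl2, −20 °C
Reagents that add atoms: tert-butyl hydroperoxide, CC(C)(C)OO
Why: In the Katsuki–Sharpless asymmetric epoxidation the titanium–tartrate complex binds the only free allylic alcohol and delivers oxygen to the C1=C6 alkene alone, D-(−)-diethyl tartrate being the enantiomer that puts the oxygen on the face giving the (1R,6R) oxirane (reagent control), while the Z geometry places C2 and C5 cis on the ring; stoichiometric titanium is used because of the branched cis substituent.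

Step 11
Reactants: 16 [(2R,3R)-3-[(1S,2Z)-1-(tert-butyldimethylsilyloxy)-3-iodobut-2-en-1-yl]-3-farnesyloxiran-2-yl]methanol
Product: 17 (2S,3R)-3-[(1S,2Z)-1-(tert-butyldimethylsilyloxy)-3-iodobut-2-en-1-yl]-3-farnesyloxirane-2-carbaldehyde
Conditions: Dess–Martin periodinane, pyridine, CH2Cl2, 0 °C
Reagents that add atoms: none
Why: Buffered Dess–Martin oxidation turns the primary epoxy alcohol into the epoxy aldehyde without opening the oxirane or epimerising C6, and the aldehyde is used at once.

Step 12
Reactants: 17 (2S,3R)-3-[(1S,2Z)-1-(tert-butyldimethylsilyloxy)-3-iodobut-2-en-1-yl]-3-farnesyloxirane-2-carbaldehyde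
Product: 19 (1R,2S,5R,6R)-2-(tert-butyldimethylsilyloxy)-1-farnesyl-4-methyl-7-oxabicyclo[4.1.0]hept-3-en-5-ol, via alkenylchromium(III) dichloride 18 (not isolated)
Conditions: CrCl2 (8 equiv), NiCl2 (5 mol%), degassed DMF–THF (3:1), rt, 0.005 M, slow addition of 17
Reagents that add atoms: none
Why: Nickel(0), generated from NiCl2 by CrCl2, inserts into the C4–I bond with retention and transmetallates to chromium(III) to give alkenylchromium 18, which adds to the C5 aldehyde through a chromium-bound four-centre transition state to form the C4–C5 bond and the chromium alkoxide of 19. The closest known reaction type is the intramolecular Nozaki–Hiyama–Kishi alkenyl iodide–aldehyde cyclisation to cyclic allylic alcohols. The ring closes in the 6-exo-trig mode, made geometrically easy because C2 and C5 are cis on the oxirane and chromium is cis to C2 on the C3=C4 alkene. The new C5 stereocentre is controlled by the C1–C6 oxirane and the C2 silyl ether: chromium bridging the aldehyde oxygen and O7 holds C5=O syn to C6–O7, and in the boat-like transition state of this 1,4-diene-like ring the C2 silyloxy group (cis to O7) and the forming C5–O–Cr bond should both be pseudo-equatorial, which is cis-1,4, so the C5 oxygen ends cis to O7. The step needs chemoselectivity (aldehyde addition without opening or reduction of the oxirane, silyl ether and skipped polyene untouched), which the weakly basic, oxophilic alkenylchromium secures, and cyclisation over oligomerisation, which high dilution secures.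

Step 13
Reactants: 19 (1R,2S,5R,6R)-2-(tert-butyldimethylsilyloxy)-1-farnesyl-4-methyl-7-oxabicyclo[4.1.0]hept-3-en-5-ol
Product: 20 (1R,2S,5R,6R)-2-(tert-butyldimethylsilyloxy)-1-farnesyl-4-methyl-7-oxabicyclo[4.1.0]hept-3-en-5-yl acetate
Conditions: Ac2O, pyridine, DMAP (cat.), CH2Cl2, 0 °C to rt
Reagents that add atoms: acetic anhydride, CC(=O)OC(C)=O
Why: DMAP-catalysed acylation of the secondary allylic alcohol installs the C5 acetate with retention while the silyl ether masks C2.

Step 14
Reactants: 20 (1R,2S,5R,6R)-2-(tert-butyldimethylsilyloxy)-1-farnesyl-4-methyl-7-oxabicyclo[4.1.0]hept-3-en-5-yl acetate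
Product: 21 (1S,2S,5R,6R)-1-farnesyl-2-hydroxy-4-methyl-7-oxabicyclo[4.1.0]hept-3-en-5-yl acetate
Conditions: HF·pyridine, pyridine, THF, 0 °C to rt
Reagents that add atoms: none
Why: Buffered HF·pyridine cleaves the Si–O bond (fluoride desilylation) under non-basic conditions in which the acetate should not migrate and the oxirane should not open.

Step 15
Reactants: 21 (1S,2S,5R,6R)-1-farnesyl-2-hydroxy-4-methyl-7-oxabicyclo[4.1.0]hept-3-en-5-yl acetate
Product: 22 (1R,5R,6R)-1-farnesyl-4-methyl-2-oxo-7-oxabicyclo[4.1.0]hept-3-en-5-yl acetate (CID121596208)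
Conditions: Dess–Martin periodinane, pyridine, CH2Cl2, 0 °C to rt
Reagents that add atoms: none
Why: Dess–Martin oxidation of the allylic C2 alcohol gives the enone and removes the temporary C2 stereocentre, leaving the C1, C5 and C6 centres of the target untouched.

**Compound list**

1 | (2E,6E)-farnesyl bromide | BrC/C=C(\C)CC/C=C(\C)CCC=C(C)C | starting material
2 | propargyl alcohol | C#CCO | starting material
3 | 2-butynal | CC#CC=O | starting material
4 | (5E,9E)-6,10,14-trimethylpentadeca-5,9,13-trien-2-yn-1-ol | OCC#CC/C=C(\C)CC/C=C(\C)CCC=C(C)C | intermediate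
5 | cyclic sodium alkenyl(alkoxy)bis(2-methoxyethoxy)aluminate (Al on the future C1 and on the C5 oxygen) | [Na+].COCCO[Al-]1(OCCOC)OCC=C1C/C=C(\C)CC/C=C(\C)CCC=C(C)C | intermediate (not isolated)
6 | (2Z,5E,9E)-3-iodo-6,10,14-trimethylpentadeca-2,5,9,13-tetraen-1-ol | OC/C=C(\I)C/C=C(\C)CC/C=C(\C)CCC=C(C)C | intermediate
7 | 4-methoxybenzyl ether of 6 | COc1ccc(COC/C=C(\I)C/C=C(\C)CC/C=C(\C)CCC=C(C)C)cc1 | intermediate
8 | (Z)-alkenyllithium from 7 (Li on C1, cis to C5) | COc1ccc(COC/C=C(\[Li])C/C=C(\C)CC/C=C(\C)CCC=C(C)C)cc1 | intermediate (not isolated)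
9 | rac-(2Z)-3-farnesyl-1-(4-methoxybenzyloxy)hept-2-en-5-yn-4-ol | COc1ccc(COC/C=C(/C/C=C(\C)CC/C=C(\C)CCC=C(C)C)C(O)C#CC)cc1 | intermediate
10 | (2Z)-3-farnesyl-1-(4-methoxybenzyloxy)hept-2-en-5-yn-4-one | COc1ccc(COC/C=C(/C/C=C(\C)CC/C=C(\C)CCC=C(C)C)C(=O)C#CC)cc1 | intermediate
11 | (2Z,4R)-3-farnesyl-1-(4-methoxybenzyloxy)hept-2-en-5-yn-4-ol | COc1ccc(COC/C=C(/C/C=C(\C)CC/C=C(\C)CCC=C(C)C)[C@@H](O)C#CC)cc1 | intermediate
12 | cyclic sodium alanate from 11 (Al on C4 and on the C2 oxygen) | [Na+].COCCO[Al-]1(OCCOC)O[C@@H](C=C1C)/C(C/C=C(\C)CC/C=C(\C)CCC=C(C)C)=C\COCc1ccc(OC)cc1 | intermediate (not isolated)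
13 | (2Z,4S,5Z)-3-farnesyl-6-iodo-1-(4-methoxybenzyloxy)hepta-2,5-dien-4-ol | COc1ccc(COC/C=C(/C/C=C(\C)CC/C=C(\C)CCC=C(C)C)[C@@H](O)/C=C(\I)C)cc1 | intermediate
14 | tert-butyldimethylsilyl ether of 13 | COc1ccc(COC/C=C(/C/C=C(\C)CC/C=C(\C)CCC=C(C)C)[C@@H](O[Si](C)(C)C(C)(C)C)/C=C(\I)C)cc1 | intermediate
15 | (2Z,4S,5Z)-4-(tert-butyldimethylsilyloxy)-3-farnesyl-6-iodohepta-2,5-dien-1-ol | OC/C=C(/C/C=C(\C)CC/C=C(\C)CCC=C(C)C)[C@@H](O[Si](C)(C)C(C)(C)C)/C=C(\I)C | intermediate
16 | [(2R,3R)-3-[(1S,2Z)-1-(tert-butyldimethylsilyloxy)-3-iodobut-2-en-1-yl]-3-farnesyloxiran-2-yl]methanol | OC[C@H]1O[C@@]1(C/C=C(\C)CC/C=C(\C)CCC=C(C)C)[C@@H](O[Si](C)(C)C(C)(C)C)/C=C(\I)C | intermediate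
17 | (2S,3R)-3-[(1S,2Z)-1-(tert-butyldimethylsilyloxy)-3-iodobut-2-en-1-yl]-3-farnesyloxirane-2-carbaldehyde (key-step precursor) | O=C[C@H]1O[C@@]1(C/C=C(\C)CC/C=C(\C)CCC=C(C)C)[C@@H](O[Si](C)(C)C(C)(C)C)/C=C(\I)C | intermediate
18 | alkenylchromium(III) dichloride from 17 (Cr on C4, cis to C2) | O=C[C@H]1O[C@@]1(C/C=C(\C)CC/C=C(\C)CCC=C(C)C)[C@@H](O[Si](C)(C)C(C)(C)C)/C=C(\[Cr](Cl)Cl)C | intermediate (not isolated)
19 | (1R,2S,5R,6R)-2-(tert-butyldimethylsilyloxy)-1-farnesyl-4-methyl-7-oxabicyclo[4.1.0]hept-3-en-5-ol (key-step product, all-cis) | O[C@@H]1C(C)=C[C@H](O[Si](C)(C)C(C)(C)C)[C@]2(C/C=C(\C)CC/C=C(\C)CCC=C(C)C)O[C@H]12 | intermediate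
20 | (1R,2S,5R,6R)-2-(tert-butyldimethylsilyloxy)-1-farnesyl-4-methyl-7-oxabicyclo[4.1.0]hept-3-en-5-yl acetate | CC(=O)O[C@@H]1C(C)=C[C@H](O[Si](C)(C)C(C)(C)C)[C@]2(C/C=C(\C)CC/C=C(\C)CCC=C(C)C)O[C@H]12 | intermediate
21 | (1S,2S,5R,6R)-1-farnesyl-2-hydroxy-4-methyl-7-oxabicyclo[4.1.0]hept-3-en-5-yl acetate | CC(=O)O[C@@H]1C(C)=C[C@H](O)[C@]2(C/C=C(\C)CC/C=C(\C)CCC=C(C)C)O[C@H]12 | intermediate
22 | (1R,5R,6R)-1-farnesyl-4-methyl-2-oxo-7-oxabicyclo[4.1.0]hept-3-en-5-yl acetate | CC(=O)O[C@@H]1C(C)=CC(=O)[C@]2(C/C=C(\C)CC/C=C(\C)CCC=C(C)C)O[C@H]12 | target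

**Step count**

Total: 15 steps. Longest linear sequence: 15 steps (from 1; 2 and 3 enter as single building blocks).

**Steps most likely to fail**

Step 12 (ring closure). The alkenylchromium may add to the aldehyde face that puts the C5 oxygen trans to O7, through an open, dipole-opposed arrangement instead of the chelate. In that case C5 is set by SN2 inversion instead of by the facial course of the ring closure. The fallback sets out from 17: the cyclisation is run as in step 12 and the (1R,2S,5S,6R) C5 epimer of 19, F1, is separated from any 19. F1 is treated with PPh3, DIAD and acetic acid in THF at 0 °C (Mitsunobu reaction), which inverts C5 and installs the acetate in one operation. The route is rejoined at 20; any 19 formed alongside is acetylated as in step 13, so both C5 epimers converge on 20.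

Step 10 (asymmetric epoxidation). Oxygen transfer may be slow because the branched C2 substituent sits cis to the hydroxymethyl group, and facial control may erode if the C2 centre opposes the tartrate. The fallback sets out from 15 and comes back at 16 (no new compound, F0). The dimeric titanium–tartrate template is given up for a vanadium(V) alkylperoxide carried by a chiral C2-symmetric bis-hydroxamic acid (VO(OiPr)3, ligand, aqueous t-BuOOH, CH2Cl2, 0 °C). This one-metal, one-ligand catalyst class is suited to Z- and 3,3-disubstituted allylic alcohols and should be less sensitive to the cis substituent; the ligand enantiomer is chosen for the (1R,6R) oxirane.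

Step 6 (transfer hydrogenation). Hydride transfer may discriminate poorly between the alkynyl and the branched alkenyl group, both of which are π-substituents. In that case the C2 centre is made by enantioselective C–C bond formation instead of ketone reduction. The fallback sets out from 7: alkenyllithium 8 (t-BuLi, Et2O, −78 °C) is formylated with DMF to (2Z)-2-farnesyl-4-(4-methoxybenzyloxy)but-2-enal F2. Propyne and dimethylzinc give methyl(prop-1-ynyl)zinc F3 in the flask, and its zinc–ProPhenol-catalysed addition to F2 (toluene, 0 °C, ligand enantiomer chosen for the R carbinol) gives the propargylic alcohol. The route is rejoined at 11, bypassing 9 and 10.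

**Further compounds**

F1 | step 12 | (1R,2S,5S,6R)-2-(tert-butyldimethylsilyloxy)-1-farnesyl-4-methyl-7-oxabicyclo[4.1.0]hept-3-en-5-ol (C5 epimer of 19) | O[C@H]1C(C)=C[C@H](O[Si](C)(C)C(C)(C)C)[C@]2(C/C=C(\C)CC/C=C(\C)CCC=C(C)C)O[C@H]12
F0 | step 10 | none | none
F2 | step 6 | (2Z)-2-farnesyl-4-(4-methoxybenzyloxy)but-2-enal | COc1ccc(COC/C=C(/C/C=C(\C)CC/C=C(\C)CCC=C(C)C)C=O)cc1
F3 | step 6 | methyl(prop-1-ynyl)zinc | C[Zn]C#CC
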